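**Retrosynthetic overview**
- The target comes from a spiro hydroxy ketone by hydroxyl-directed ketone reduction; the trans Br/Cl pair of ring B comes from a ring B alkene through a transient bromo ether that fixes the bromonium face.
- The ring B β,γ-enone comes from 1,4-hydrogenation of a spiro[5.5]undeca-2,4-dien-1-one.
- Key disconnection: the spiro C–CMe2 bond. A bromonium-triggered ipso (ortho) dearomatising spirocyclisation of an aryl silyl ether closes ring A and installs C–Br, CMe2 and the spiro centre in one step.
- The cyclisation substrate is a disiloxane-bridged diol made by asymmetric homoprenyl Grignard addition to 2'-hydroxy-4'-methylacetophenone.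
- Ring order: ring B is the starting arene; ring A is closed in the key step; ring B is then reduced and halogenated.

Assumption: 1 and 2 are purchased, and the enantiomer of the chiral ligand in step 1 is chosen so that the (R)-carbinol is formed (≥90% ee assumed with the phenol carried as its magnesium phenoxide).

Step 1
Reactants: 1 2'-hydroxy-4'-methylacetophenone; 2 5-bromo-2-methylpent-2-ene
Product: 4 (R)-2-(2-hydroxy-6-methylhept-5-en-2-yl)-5-methylphenol, via homoprenylmagnesium bromide 3 (not isolated)
Conditions: 2, Mg, THF, 40 °C; then 1, chiral trans-1,2-diaminocyclohexane-derived N,N,O-aminophenol ligand (1.1 equiv), 3 (3.5 equiv), toluene, −78 °C; then H2O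
Reagents that add atoms: none
Why: Ligand-mediated asymmetric 1,2-addition of a Grignard reagent to an aryl methyl ketone, in which the chiral magnesium aminophenoxide complex differentiates the two ketone faces and sets the (R)-tertiary carbinol centre.

Step 2
Reactants: 4 (R)-2-(2-hydroxy-6-methylhept-5-en-2-yl)-5-methylphenol
Product: 5 (6R)-2,2,4,4-tetraisopropyl-6,9-dimethyl-6-(4-methylpent-3-en-1-yl)-6H-benzo[f][1,3,5,2,4]trioxadisilocine (cyclic disiloxanediyl ether of 4)
Conditions: TIPDSCl2, silver triflate (AgOSO2CF3), 2,6-lutidine, CH2Cl2, −40 °C to rt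
Reagents that add atoms: 1,3-dichloro-1,1,3,3-tetraisopropyldisiloxane (TIPDSCl2) CC(C)[Si](Cl)(C(C)C)O[Si](Cl)(C(C)C)C(C)C
Why: Silyl triflate silylation (phenol first, then ring closure on the tertiary alcohol) gives the eight-membered cyclic disiloxane, which masks both hydroxyls, keeps the arene an electron-rich silyl ether and holds the benzylic C–O bond out of the arene plane; no stereocentre is touched.

Step 3
Reactants: 5 cyclic disiloxanediyl ether
Product: 7 (6S,8R,11R)-8-bromo-11-[(3-hydroxy-1,1,3,3-tetraisopropyldisiloxan-1-yl)oxy]-3,7,7,11-tetramethylspiro[5.5]undeca-2,4-dien-1-one, via silyl bromide 6 (not isolated)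
Conditions: Et2SBr·SbCl5Br (1.1 equiv), MeNO2, −25 °C, 5 min; then H2O/NaHCO3 work-up
Reagents that add atoms: bromodiethylsulfonium bromopentachloroantimonate CC[S+](Br)CC.Cl[Sb-](Cl)(Cl)(Cl)(Cl)Br; water O
Why: Proposed new method: Br+ transfer to the trisubstituted alkene gives a bromonium ion that is opened at its tertiary carbon by the ipso carbon ortho to the siloxy group (6-endo, arenium ion stabilised by O-silyl and the para methyl), and loss of silicon from the O-silyl oxocarbenium ion to bromide gives the 6,6-disubstituted cyclohexa-2,4-dienone; the closest known reactions are bromonium-induced cation-π cyclisations terminated by arenes and alkylative ipso-dearomatisation of phenols, and the chair transition state with Br equatorial (anti addition), the tethered C–O bond anti to the forming bond (its methyl axial) and the siloxy-bearing ortho carbon beside the ring CH2 rather than beside the buttressed axial methyl sets the spiro and C–Br centres relative to the carbinol centre.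

Step 4
Reactants: 7 spirodienone silanol
Product: 8 (6S,8R,11R)-8-bromo-11-[(3-hydroxy-1,1,3,3-tetraisopropyldisiloxan-1-yl)oxy]-3,7,7,11-tetramethylspiro[5.5]undec-3-en-1-one
Conditions: (η6-naphthalene)Cr(CO)3 (20 mol %), H2 (50 atm), THF, 45 °C
Reagents that add atoms: none
Why: (Arene)Cr(CO)3-catalysed 1,4-hydrogenation is specific for cisoid 1,3-dienes and adds H2 to the diene termini (C2 and C5), leaving the C3=C4 alkene of the β,γ-unsaturated ketone without touching C=O, C–Br or silicon; no stereocentre is formed.

Step 5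
Reactants: 8 β,γ-enone silanol
Product: 9 (6S,8R,11R)-8-bromo-11-hydroxy-3,7,7,11-tetramethylspiro[5.5]undec-3-en-1-one
Conditions: HF·pyridine, pyridine, THF, 0 °C to rt
Reagents that add atoms: none
Why: Buffered acidic fluoride cleaves the Si–O bonds and frees the tertiary alcohol only now, when ring B can no longer aromatise by retro-aldol cleavage; the non-basic conditions avoid retro-aldol and alkene conjugation.

Step 6
Reactants: 9 hydroxy β,γ-enone
Product: 11 (3S,4S,6S,8R,11R)-4,8-dibromo-3-chloro-11-hydroxy-3,7,7,11-tetramethylspiro[5.5]undecan-1-one, via bromo ether 10 (not isolated)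
Conditions: NBS (1.05 equiv), CH2Cl2, 0 °C, dark; then BCl3 (3 equiv), −78 to −40 °C; then H2O
Reagents that add atoms: N-bromosuccinimide O=C1CCC(=O)N1Br; boron trichloride ClB(Cl)Cl
Why: Proposed new method: bromoetherification fixes the bromonium face because the tertiary OH, which sits under ring B, can only capture the bromonium ion on the opposite face (giving the 6-oxabicyclo[3.2.1] ether, as in iodoetherification of cyclohex-3-enylmethanols), and BCl3 then ionises the C4–O bond with anchimeric help from the anti bromine to regenerate that same bromonium ion, which chloride opens at the tertiary carbon (Markovnikov, anti) to give Br on the face of the CMe2 arm and Cl on the face of the carbinol arm; the closest known reactions are BCl3 ether cleavage and bromonium regeneration from β-bromo ethers.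

Step 7
Reactants: 11 bromochloro hydroxy ketone
Product: 12 (1R,4R,6R,7S,9S,10S)-4,10-dibromo-9-chloro-1,5,5,9-tetramethylspiro[5.5]undecane-1,7-diol (CNP0298877.1)
Conditions: Me4NBH(OAc)3, MeCN/AcOH, −20 °C
Reagents that add atoms: none
Why: Hydroxyl-directed reduction (Evans–Saksena type): the tertiary OH exchanges onto boron and delivers hydride to the ketone face it sits on, which is also the face left open by the axial methyl on the chlorine-bearing carbon, so the new OH lies on the face of the CMe2 arm (7S).

**Compound list**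
1 | 2'-hydroxy-4'-methylacetophenone | CC(=O)c1ccc(C)cc1O | starting material
2 | 5-bromo-2-methylpent-2-ene | CC(C)=CCCBr | starting material
3 | (4-methylpent-3-en-1-yl)magnesium bromide | CC(C)=CCC[Mg]Br | intermediate
4 | (R)-2-(2-hydroxy-6-methylhept-5-en-2-yl)-5-methylphenol | CC(C)=CCC[C@@](C)(O)c1ccc(C)cc1O | intermediate
5 | (6R)-2,2,4,4-tetraisopropyl-6,9-dimethyl-6-(4-methylpent-3-en-1-yl)-6H-benzo[f][1,3,5,2,4]trioxadisilocine | CC(C)=CCC[C@@]1(C)O[Si](C(C)C)(C(C)C)O[Si](C(C)C)(C(C)C)Oc2cc(C)ccc12 | intermediate
6 | (6S,8R,11R)-8-bromo-11-[(3-bromo-1,1,3,3-tetraisopropyldisiloxan-1-yl)oxy]-3,7,7,11-tetramethylspiro[5.5]undeca-2,4-dien-1-one | CC1(C)[C@H](Br)CC[C@@](C)(O[Si](C(C)C)(C(C)C)O[Si](Br)(C(C)C)C(C)C)[C@]12C=CC(C)=CC2=O | intermediate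
7 | (6S,8R,11R)-8-bromo-11-[(3-hydroxy-1,1,3,3-tetraisopropyldisiloxan-1-yl)oxy]-3,7,7,11-tetramethylspiro[5.5]undeca-2,4-dien-1-one | CC1(C)[C@H](Br)CC[C@@](C)(O[Si](C(C)C)(C(C)C)O[Si](O)(C(C)C)C(C)C)[C@]12C=CC(C)=CC2=O | intermediate
8 | (6S,8R,11R)-8-bromo-11-[(3-hydroxy-1,1,3,3-tetraisopropyldisiloxan-1-yl)oxy]-3,7,7,11-tetramethylspiro[5.5]undec-3-en-1-one | CC1(C)[C@H](Br)CC[C@@](C)(O[Si](C(C)C)(C(C)C)O[Si](O)(C(C)C)C(C)C)[C@]12CC=C(C)CC2=O | intermediate
9 | (6S,8R,11R)-8-bromo-11-hydroxy-3,7,7,11-tetramethylspiro[5.5]undec-3-en-1-one | CC1(C)[C@H](Br)CC[C@@](C)(O)[C@]12CC=C(C)CC2=O | intermediate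
10 | (3R,4R,6S,8R,11R)-3,8-dibromo-4,11-epoxy-3,7,7,11-tetramethylspiro[5.5]undecan-1-one (ether O on C4 anti to the C3 bromine) | CC1(C)[C@H](Br)CC[C@@](C)(O2)[C@]13C[C@@H]2[C@](C)(Br)CC3=O | intermediate
11 | (3S,4S,6S,8R,11R)-4,8-dibromo-3-chloro-11-hydroxy-3,7,7,11-tetramethylspiro[5.5]undecan-1-one | CC1(C)[C@H](Br)CC[C@@](C)(O)[C@]12C[C@H](Br)[C@@](C)(Cl)CC2=O | intermediate
12 | (1R,4R,6R,7S,9S,10S)-4,10-dibromo-9-chloro-1,5,5,9-tetramethylspiro[5.5]undecane-1,7-diol | CC1(C)[C@H](Br)CC[C@@](C)(O)[C@]12C[C@H](Br)[C@@](C)(Cl)C[C@@H]2O | target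

**Step count and risks**
Total steps: 7. Longest linear sequence: 7 (fully linear).

The three steps most likely to fail:

Step 3 (key spirocyclisation). The risks are ring bromination or O-capture instead of ipso attack, and formation of the carbinol or spiro epimers if the eight-membered tether does not hold the C–O bond anti to the forming bond. The fallback sets out from 5 and comes back at 7. It replaces Br+ by a softer electrophile that does not brominate arenes: Hg(OCOCF3)2 in MeNO2 at −20 °C, then aqueous NaCl, gives through the same chair the alkylmercuric chloride (6S,8R,11R)-8-(chloromercurio)-11-[(3-hydroxy-1,1,3,3-tetraisopropyldisiloxan-1-yl)oxy]-3,7,7,11-tetramethylspiro[5.5]undeca-2,4-dien-1-one F1. Brominative demercuration with Br2/LiBr in pyridine under O2 then replaces mercury by bromine with retention and returns 7. This fallback addresses chemoselectivity only; it does not correct an epimer problem.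

Step 6 (bromo ether, then chloride opening). The risks are chloride return at the secondary carbon, halide scrambling, or ionisation of the wrong C–O bond. The fallback sets out from 8 and comes back at 11. It abandons the ether relay and adds BrCl directly to the silyl-protected alkene with Bu4N+ BrCl2− in CH2Cl2 at −40 °C, relying on the bulky disiloxanyloxy arm under ring B to send Br+ to the opposite face, giving (3S,4S,6S,8R,11R)-4,8-dibromo-3-chloro-11-[(3-hydroxy-1,1,3,3-tetraisopropyldisiloxan-1-yl)oxy]-3,7,7,11-tetramethylspiro[5.5]undecan-1-one F2. HF·pyridine then frees the tertiary alcohol and returns 11. Face selectivity in this variant is less secure than in the main step.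

Step 4 (1,4-hydrogenation). The diene terminus next to the spiro centre is hindered on both faces, so the Cr(CO)3 fragment may not bind. The fallback sets out from 7 and comes back at 8. RhCl(PPh3)3/H2 in benzene reduces only the disubstituted γ,δ-alkene to the conjugated enone (6S,8R,11R)-8-bromo-11-[(3-hydroxy-1,1,3,3-tetraisopropyldisiloxan-1-yl)oxy]-3,7,7,11-tetramethylspiro[5.5]undec-2-en-1-one F3. γ-Deprotonation with KN(SiMe3)2 in THF at −78 °C (no α' hydrogens are present) and kinetic α-protonation with AcOH then deconjugates it to 8.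

**Further compounds**
F1 | step 3 | (6S,8R,11R)-8-(chloromercurio)-11-[(3-hydroxy-1,1,3,3-tetraisopropyldisiloxan-1-yl)oxy]-3,7,7,11-tetramethylspiro[5.5]undeca-2,4-dien-1-one | CC1(C)[C@H]([Hg]Cl)CC[C@@](C)(O[Si](C(C)C)(C(C)C)O[Si](O)(C(C)C)C(C)C)[C@]12C=CC(C)=CC2=O
F2 | step 6 | (3S,4S,6S,8R,11R)-4,8-dibromo-3-chloro-11-[(3-hydroxy-1,1,3,3-tetraisopropyldisiloxan-1-yl)oxy]-3,7,7,11-tetramethylspiro[5.5]undecan-1-one | CC1(C)[C@H](Br)CC[C@@](C)(O[Si](C(C)C)(C(C)C)O[Si](O)(C(C)C)C(C)C)[C@]12C[C@H](Br)[C@@](C)(Cl)CC2=O
F3 | step 4 | (6S,8R,11R)-8-bromo-11-[(3-hydroxy-1,1,3,3-tetraisopropyldisiloxan-1-yl)oxy]-3,7,7,11-tetramethylspiro[5.5]undec-2-en-1-one | CC1(C)[C@H](Br)CC[C@@](C)(O[Si](C(C)C)(C(C)C)O[Si](O)(C(C)C)C(C)C)[C@]12CCC(C)=CC2=O
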